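**Retrosynthetic overview**

1. The C5–CH2 bond between the two halves is cut first: acid-mediated benzylation of (3R)-6,8-dihydroxy-3,7-dimethylisochroman-1-one at C5 by 6-(hydroxymethyl)eugenin, which is made from eugenin through its C6 iodide.
2. The lactone is opened at O2–C1 to an (R)-2-hydroxypropyl benzoate, which goes back through the methyl ketone and a Weinreb amide to a homophthalate diester.
3. The strategy rests on this feature: on the benzene ring of the isochromanone, the fusion carbons C4a and C8a carry two neighbouring carbon substituents (the C4 methylene and the C1 carboxyl), and the C8 oxygen sits directly beside C8a. That pattern is what a malonate C–C bond leaves when it adds across an aryne C4a≡C8a, so C4a–C4 and C8a–C1 are cut together to a silylaryl triflate and dimethyl malonate.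
4. The silylaryl triflate comes from 2,6-dimethoxytoluene by C–H borylation/oxidation, bromination and retro-Brook rearrangement/triflation.
5. Ring order: the benzene ring and the chromone are bought; the key step closes no lasting ring; the lactone ring is the only ring formed (step 8).

Key step: step 4

Remark: C3 of the isochromanone is read as R from the SMILES; in step 7 the sense of hydride delivery is set by the choice of catalyst enantiomer.

**Route**

Step 1
Reactants: 1 2,6-dimethoxytoluene
Product: 3 3,5-dimethoxy-4-methylphenol, via arylboronate 2 (not isolated)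
Conditions: [Ir(OMe)(cod)]2 (1.5 mol %), dtbpy (3 mol %), HBpin (1.5 equiv), hexane, 50 °C; then aq. NaOH, 30% H2O2, THF, 0 °C
Reagents that add atoms: hydrogen peroxide, OO (phenol oxygen of 3); pinacolborane, CC1(C)OBOC1(C)C (boron and pinacol of 2 only)
Why: Iridium-catalysed C–H borylation is governed by sterics and should take C4, the only ring C–H of 1 with no ortho substituent, after which alkaline peroxide oxidation of the C–B bond (1,2-aryl shift from boron to oxygen) gives the phenol.

Step 2
Reactants: 3 3,5-dimethoxy-4-methylphenol
Product: 4 2-bromo-3,5-dimethoxy-4-methylphenol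
Conditions: NBS (1.0 equiv), CH2Cl2, −78 °C → 0 °C
Reagents that add atoms: N-bromosuccinimide, O=C1CCC(=O)N1Br
Why: Electrophilic aromatic bromination can only reach the two symmetry-equivalent free positions of 3, each ortho to the hydroxyl and activated by both methoxy groups, and one equivalent of NBS at low temperature should hold it at the monobromide.

Step 3
Reactants: 4 2-bromo-3,5-dimethoxy-4-methylphenol
Product: 7 3,5-dimethoxy-4-methyl-2-(trimethylsilyl)phenyl trifluoromethanesulfonate, via silyl ether 5 (not isolated), via lithium phenoxide 6 (not isolated)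
Conditions: HMDS, THF, 70 °C; evaporate; n-BuLi, THF, −100 °C → −80 °C; Tf2O, −100 °C → rt
Reagents that add atoms: hexamethyldisilazane, C[Si](C)(C)N[Si](C)(C)C; trifluoromethanesulfonic anhydride, O=S(=O)(OS(=O)(=O)C(F)(F)F)C(F)(F)F; n-butyllithium, [Li]CCCC (lithium of 6 only)
Why: O-silylation, bromine–lithium exchange with 1,3 O→C silyl shift (retro-Brook rearrangement) and O-triflation of the freed phenoxide form the standard sequence to o-silylaryl triflates and place silicon on the carbon that carried bromine.

Step 4
Reactants: 7 3,5-dimethoxy-4-methyl-2-(trimethylsilyl)phenyl trifluoromethanesulfonate; 8 dimethyl malonate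
Product: 11 methyl 2,4-dimethoxy-6-(2-methoxy-2-oxoethyl)-3-methylbenzoate, via aryne 9 (not isolated), via benzocyclobutenoxide 10 (not isolated)
Conditions: 8 (1.5 equiv), KF (3 equiv), 18-crown-6 (3 equiv), THF (0.05 M), 0 °C → rt
Reagents that add atoms: potassium fluoride, [K+].[F-] (potassium of 10 only)
Why: Fluoride strips the silyl group of 7 and triflate departs to give aryne 9; the potassium enolate of 8 adds to the aryne carbon remote from the flanking methoxy group (the future C4a), the aryl anion formed at the future C8a closes onto one ester carbonyl (4-exo-trig) to give benzocyclobutenoxide 10, and 10 opens by retro-aldol-type cleavage of the former malonate C–C bond to the benzylic ester enolate of 11. The closest known reaction type is the fluoride-induced acyl-alkylation of arynes by beta-ketoesters and malonates (aryne sigma-bond insertion) from o-silylaryl triflates. The only ring closed is the transient four-membered ring of 10, which does not survive, so 11 has no new ring and no stereocentre. The step needs site selectivity on an unsymmetrical aryne: the methoxy group next to the triple bond bends and polarises it, so that the carbon meta to that oxygen is the electrophilic one and negative charge builds up ortho to the inductively withdrawing C–O bond. It also needs mono-insertion, which excess 8 and high dilution should favour over protonation of the aryl anion or a second arylation of the product enolate.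

Step 5
Reactants: 11 methyl 2,4-dimethoxy-6-(2-methoxy-2-oxoethyl)-3-methylbenzoate
Product: 12 methyl 2,4-dimethoxy-6-{2-[methoxy(methyl)amino]-2-oxoethyl}-3-methylbenzoate
Conditions: MeNH(OMe)·HCl (2 equiv), AlMe3 (2 equiv), CH2Cl2, 0 °C → rt; aq. HCl work-up
Reagents that add atoms: N,O-dimethylhydroxylamine hydrochloride, CNOC.Cl
Why: Weinreb aminolysis by the aluminium amide should take only the unhindered acetate ester, because the benzoate is flanked by a methoxy group and the CH2 arm and is shielded from tetrahedral attack.

Step 6
Reactants: 12 methyl 2,4-dimethoxy-6-{2-[methoxy(methyl)amino]-2-oxoethyl}-3-methylbenzoate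
Product: 13 methyl 2,4-dimethoxy-3-methyl-6-(2-oxopropyl)benzoate
Conditions: MeMgBr (2 equiv), THF, −20 °C → 0 °C; aq. NH4Cl
Reagents that add atoms: methylmagnesium bromide, C[Mg]Br
Why: Grignard addition to a Weinreb amide stops at the chelated tetrahedral adduct, which collapses to the methyl ketone only on work-up, while the di-ortho-substituted benzoate should not react at 0 °C.

Step 7
Reactants: 13 methyl 2,4-dimethoxy-3-methyl-6-(2-oxopropyl)benzoate
Product: 14 methyl 6-[(2R)-2-hydroxypropyl]-2,4-dimethoxy-3-methylbenzoate
Conditions: RuCl(TsDPEN)(p-cymene) (1 mol %, whichever enantiomer gives the (R)-alcohol), HCO2H/Et3N (5:2), 30 °C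
Reagents that add atoms: none
Why: Noyori–Ikariya asymmetric transfer hydrogenation delivers hydride and proton through an outer-sphere six-membered transition state, and the appropriate catalyst enantiomer should attack the Si face of the ketone, setting C3 as R under catalyst control.

Step 8
Reactants: 14 methyl 6-[(2R)-2-hydroxypropyl]-2,4-dimethoxy-3-methylbenzoate
Product: 15 (3R)-6,8-dimethoxy-3,7-dimethyl-3,4-dihydro-1H-isochromen-1-one
Conditions: p-TsOH·H2O (10 mol %), toluene, 80 °C
Reagents that add atoms: none
Why: Acid-catalysed lactonisation (intramolecular transesterification, 6-exo-trig) overcomes the hindrance of the benzoate by proximity and breaks no bond at C3, so the configuration is retained.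

Step 9
Reactants: 15 (3R)-6,8-dimethoxy-3,7-dimethyl-3,4-dihydro-1H-isochromen-1-one
Product: 16 (3R)-6,8-dihydroxy-3,7-dimethyl-3,4-dihydro-1H-isochromen-1-one
Conditions: BBr3 (5 equiv), CH2Cl2, −78 °C → rt; then H2O
Reagents that add atoms: none
Why: Boron tribromide ether cleavage (boron coordination, then bromide attack on the methyl group) should remove both aryl methyl ethers, the C8 ether first through its chelate with the lactone carbonyl, and leave the lactone and C3 untouched.

Step 10
Reactants: 17 eugenin (5-hydroxy-7-methoxy-2-methyl-4H-chromen-4-one)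
Product: 18 5-hydroxy-6-iodo-7-methoxy-2-methyl-4H-chromen-4-one
Conditions: BnMe3N·ICl2 (1.05 equiv), CaCO3, CH2Cl2/MeOH, rt
Reagents that add atoms: benzyltrimethylammonium dichloroiodate, C[N+](C)(C)Cc1ccccc1.Cl[I-]Cl
Why: Electrophilic iodination of 5-hydroxy-7-alkoxychromones and flavones by dichloroiodate should go ortho to the chelated C5 hydroxyl, at C6 and not C8, with CaCO3 taking up the HCl.

Step 11
Reactants: 18 5-hydroxy-6-iodo-7-methoxy-2-methyl-4H-chromen-4-one
Product: 19 5-hydroxy-6-(hydroxymethyl)-7-methoxy-2-methyl-4H-chromen-4-one
Conditions: Bu3SnCH2OH (1.5 equiv), Pd(PPh3)4 (5 mol %), 1,4-dioxane, 100 °C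
Reagents that add atoms: (tributylstannyl)methanol, CCCC[Sn](CCCC)(CCCC)CO
Why: Migita–Kosugi–Stille coupling of the aryl iodide with the hydroxymethylstannane transfers the CH2OH group in preference to butyl and fixes the one-carbon unit at C6 without touching the chromone.

Step 12
Reactants: 16 (3R)-6,8-dihydroxy-3,7-dimethyl-3,4-dihydro-1H-isochromen-1-one; 19 5-hydroxy-6-(hydroxymethyl)-7-methoxy-2-methyl-4H-chromen-4-one
Product: 20 (3R)-6,8-dihydroxy-5-[(5-hydroxy-7-methoxy-2-methyl-4-oxo-4H-chromen-6-yl)methyl]-3,7-dimethyl-3,4-dihydro-1H-isochromen-1-one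
Conditions: 16 (2 equiv), slow addition of 19, p-TsOH·H2O (10 mol %), 1,4-dioxane, 60 °C
Reagents that add atoms: none
Why: Acid-promoted ionisation of the o-hydroxybenzyl alcohol gives an o-quinone methide/benzylic cation stabilised by the C5 hydroxyl and C7 methoxy groups, and Friedel–Crafts benzylation of 16 can only occur at C5, its single free ring carbon (ortho to the C6 hydroxyl, para to the C8 hydroxyl), while the remote C3 centre is not affected.

**Compound list**

1 | 2,6-dimethoxytoluene | COc1cccc(OC)c1C | starting material
2 | 2-(3,5-dimethoxy-4-methylphenyl)-4,4,5,5-tetramethyl-1,3,2-dioxaborolane | COc1cc(cc(OC)c1C)B1OC(C)(C)C(C)(C)O1 | intermediate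
3 | 3,5-dimethoxy-4-methylphenol | COc1cc(O)cc(OC)c1C | intermediate
4 | 2-bromo-3,5-dimethoxy-4-methylphenol | COc1cc(O)c(Br)c(OC)c1C | intermediate
5 | (2-bromo-3,5-dimethoxy-4-methylphenoxy)trimethylsilane | COc1cc(O[Si](C)(C)C)c(Br)c(OC)c1C | intermediate
6 | lithium 3,5-dimethoxy-4-methyl-2-(trimethylsilyl)phenolate | [Li+].[O-]c1cc(OC)c(C)c(OC)c1[Si](C)(C)C | intermediate
7 | 3,5-dimethoxy-4-methyl-2-(trimethylsilyl)phenyl trifluoromethanesulfonate | COc1cc(OS(=O)(=O)C(F)(F)F)c([Si](C)(C)C)c(OC)c1C | intermediate
8 | dimethyl malonate | COC(=O)CC(=O)OC | starting material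
9 | 3,5-dimethoxy-4-methylbenzyne (1,2-didehydro-3,5-dimethoxy-4-methylbenzene) | COC1=C(C)C(OC)=CC#C1 | intermediate
10 | potassium 2,4,8-trimethoxy-7-(methoxycarbonyl)-3-methylbicyclo[4.2.0]octa-1,3,5-trien-8-olate | [K+].COC(=O)C1c2cc(OC)c(C)c(OC)c2C1([O-])OC | intermediate
11 | methyl 2,4-dimethoxy-6-(2-methoxy-2-oxoethyl)-3-methylbenzoate | COC(=O)Cc1cc(OC)c(C)c(OC)c1C(=O)OC | intermediate
12 | methyl 2,4-dimethoxy-6-{2-[methoxy(methyl)amino]-2-oxoethyl}-3-methylbenzoate | CON(C)C(=O)Cc1cc(OC)c(C)c(OC)c1C(=O)OC | intermediate
13 | methyl 2,4-dimethoxy-3-methyl-6-(2-oxopropyl)benzoate | CC(=O)Cc1cc(OC)c(C)c(OC)c1C(=O)OC | intermediate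
14 | methyl 6-[(2R)-2-hydroxypropyl]-2,4-dimethoxy-3-methylbenzoate | COC(=O)c1c(C[C@@H](C)O)cc(OC)c(C)c1OC | intermediate
15 | (3R)-6,8-dimethoxy-3,7-dimethyl-3,4-dihydro-1H-isochromen-1-one | COc1cc2C[C@@H](C)OC(=O)c2c(OC)c1C | intermediate
16 | (3R)-6,8-dihydroxy-3,7-dimethyl-3,4-dihydro-1H-isochromen-1-one | Cc1c(O)cc2C[C@@H](C)OC(=O)c2c1O | intermediate
17 | eugenin (5-hydroxy-7-methoxy-2-methyl-4H-chromen-4-one) | COc1cc(O)c2c(c1)oc(C)cc2=O | starting material
18 | 5-hydroxy-6-iodo-7-methoxy-2-methyl-4H-chromen-4-one | COc1cc2oc(C)cc(=O)c2c(O)c1I | intermediate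
19 | 5-hydroxy-6-(hydroxymethyl)-7-methoxy-2-methyl-4H-chromen-4-one | COc1cc2oc(C)cc(=O)c2c(O)c1CO | intermediate
20 | (3R)-6,8-dihydroxy-5-[(5-hydroxy-7-methoxy-2-methyl-4-oxo-4H-chromen-6-yl)methyl]-3,7-dimethyl-3,4-dihydro-1H-isochromen-1-one | COc1cc2oc(C)cc(=O)c2c(O)c1Cc1c(O)c(C)c(O)c2c1C[C@@H](C)OC2=O | target

**Step count**

Total: 12 steps. Longest linear sequence: 10 steps (steps 1–9, then step 12); the eugenin branch (steps 10–11) joins at step 12.

**Steps most likely to fail**

1. Step 4 (aryne insertion). The aryl anion at the future C8a may be protonated by malonate before it closes onto the ester, which gives plain C-arylation without carboxyl transfer. The product enolate may also capture a second aryne, or fluoride may attack the sulfur of the triflate and return the phenoxide. The fallback replaces the aryne by toluate-anion chemistry. It sets out from arylboronate 2, isolated after the borylation of step 1 instead of being oxidised. Suzuki–Miyaura methylation (MeI, Pd(PPh3)4, K3PO4, DMF/H2O, 60 °C) should give 1,3-dimethoxy-2,5-dimethylbenzene F1. NBS in MeCN brominates one of its two equivalent free positions to 1-bromo-2,4-dimethoxy-3,6-dimethylbenzene F2. Bromine–lithium exchange (n-BuLi, THF, −78 °C) and quenching with ClCO2Me give methyl 2,4-dimethoxy-3,6-dimethylbenzoate F3. Lateral lithiation of the methyl group ortho to the ester (LDA, 2 equiv, THF, −78 °C) and acylation with N-methoxy-N-methylacetamide give ketone 13, where the route is rejoined before step 7.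

2. Step 12 (union of the halves). Ionisation of 19 may outrun capture by 16, so that the benzylic cation attacks C8 of a second chromone unit or a phenolic oxygen and the material is lost to oligomers. The fallback sets out from iodide 18. Suzuki–Miyaura aminomethylation with potassium [(dimethylamino)methyl]trifluoroborate (Pd(OAc)2, XPhos, Cs2CO3, THF/H2O, 80 °C) should give the Mannich base 6-[(dimethylamino)methyl]-5-hydroxy-7-methoxy-2-methyl-4H-chromen-4-one F4. Heating F4 with 16 in 1,4-dioxane at 100 °C releases the o-quinone methide slowly under non-acidic conditions. There the liberated amine turns 16 into its more nucleophilic phenoxide, which should add through C5 (the classical Mannich-base route to unsymmetrical methylene-bridged phenols). This gives 20 directly, so the fallback comes back to the route at 20.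

3. Step 7 (asymmetric transfer hydrogenation). The catalyst has to tell an arylmethyl group from a methyl group, both sp3 carbons, so facial discrimination may be poor and the enantiomeric purity of 14 too low. The fallback moves the stereo-defining event from the ketone to an alkene and sets out from ketone 13. p-TsOH in toluene at reflux closes the enol oxygen onto the ester with loss of methanol to give the isocoumarin 6,8-dimethoxy-3,7-dimethyl-1H-isochromen-1-one F5. Enantioselective hydrogenation of its C3=C4 bond follows, a known reaction of 3-alkylisocoumarins, under H2 with a chiral ruthenium N-heterocyclic carbene–diamine catalyst. The catalyst is prepared from Ru(cod)(2-methylallyl)2, a chiral imidazolinium salt, KOt-Bu and enantiopure 1,2-diphenylethylenediamine, its enantiomer chosen for the (R)-product. This gives lactone 15, where the route is rejoined before step 9.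

**Further compounds**

F1 | step 4 | 1,3-dimethoxy-2,5-dimethylbenzene | COc1cc(C)cc(OC)c1C
F2 | step 4 | 1-bromo-2,4-dimethoxy-3,6-dimethylbenzene | COc1cc(C)c(Br)c(OC)c1C
F3 | step 4 | methyl 2,4-dimethoxy-3,6-dimethylbenzoate | COC(=O)c1c(C)cc(OC)c(C)c1OC
F4 | step 12 | 6-[(dimethylamino)methyl]-5-hydroxy-7-methoxy-2-methyl-4H-chromen-4-one | COc1cc2oc(C)cc(=O)c2c(O)c1CN(C)C
F5 | step 7 | 6,8-dimethoxy-3,7-dimethyl-1H-isochromen-1-one | COc1cc2cc(C)oc(=O)c2c(OC)c1C
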